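| flask | starting material | temperature | remark | time |
|---|---|---|---|---|
| autumn | 10 mM | 100 °C | the very flask that is asked about, followed so far |  |
| dusk | 20 mM | 85 °C | run made earlier |  |
| flask | 10 mM | 100 °C |  | 8.0 d |

| run | time / h | target / % | starting material / % |
|---|---|---|---|
| autumn | 15.0 | 20.0 | 9.6 |
| autumn | 40.0 | 18.9 | 7.5 |
| autumn | 72.0 | 21.8 | 8.8 |
| autumn | 192 | 19.3 | 7.9 |
| dusk | 10.0 | 6.2 | 45.7 |
| dusk | 20.0 | 8.3 | 21.8 |
| dusk | 30.0 | 10.3 | 10.8 |
| dusk | 40.0 | 11.0 | 7.8 |

(each reading ± 1 percentage point)
- green: at 8.0 d take out 90% of the target then present, then wait 2.5 d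
- grey: at 8.0 d raise the temperature by 25 K, then wait 2.5 d
- violet: at 8.0 d add starting material, 50.0% of the amount charged, then wait 2.5 d
- blue: change nothing and wait 2.5 d more
- target taken out counts as made
- additions bring no volume worth counting
- target, in percent of the starting material first charged, at 8.0 d
- which option adds most target ("none" when 2 percentage points or less is all one gets) (green / grey / violet / blue / none)
- target present, with what was taken out counted in, in percent of the starting material first charged, after grey
- target present, with what was taken out counted in, in percent of the starting material first charged, after blue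

- In the autumn flask, target and starting material together read 27.2% at 192 h, less than the charge, so the rest sits in something I cannot see.
- The four readings of that sum show no trend beyond their scatter, so the unseen part reads level too. I read this as a reversible pool at rest, that is, thermodynamic control, though an inert rest would read the same and green would then gain nothing.
- The mean target reading gives 20.0%, counting the whole charge as pool: this is the refill share s, c(target) over the summed c of everything interconverting with it.
- Taking out a fraction x leaves a pool of 1 − x·s, which refills to the same share, so the gain is x·s·(1 − s), here 14 percentage points. Adding a fraction a gains a·s, here 10 points. The wait of 2.5 d is longer than the 40.0 h by which the autumn readings stand level.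
- Turned round, violet overtakes green once s passes 1 − a/x, which is 44.4%. The autumn flask stands 24 points below that, against a scatter of 1 point, so I commit to green, with 20.0% now and after blue.
- The forecast gives 20% now, violet as best, 20.5% after grey and 20% after blue: “Target is a stable end product, not in equilibrium, so removing it gains nothing”. We part on green.
- The autumn flask gives 19.8% now. Green adds 14 points, violet 9.9 points, grey 0.98 points and blue −0.099 points, so green is best, with 20.8% after grey and 19.7% after blue.

    starting material ⇌ target (K = 2.60, k = 1.00 × 10⁻⁵ s⁻¹, Ea = 122 kJ mol⁻¹, ΔH = −38.0 kJ mol⁻¹)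
    target ⇌ isomer of the product (K = 3.40, k = 4.50 × 10⁻⁵ s⁻¹, Ea = 108 kJ mol⁻¹, ΔH = −32.0 kJ mol⁻¹)
    isomer of the product ⇌ starting material (k = 4.60 × 10⁻⁶ s⁻¹, Ea = 124 kJ mol⁻¹)
    2 starting material → self-condensation product A (k = 1.90 × 10⁻⁴ M⁻¹ s⁻¹, Ea = 94.0 kJ mol⁻¹)
    2 starting material → self-condensation product B (k = 9.40 × 10⁻⁷ M⁻¹ s⁻¹, Ea = 118 kJ mol⁻¹)
    (constants at 100 °C)

- My 14 points stands beside that 14 points. The neighbour flask kept at 85 °C holds share 15.5% among starting material, target and isomer of the product, also below 44.4%. In the autumn flask that share is 20.9% at 192 h and 20.9% at 1920 h, ten times that time, yet the flask is not at rest: self-condensation product A climbs from 5.27% at 192 h to 17.1% at 1920 h, and target falls by 2.5 points to 17.3% at 1920 h.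

(The data are simulated with made-up constants, and the scatter is random.)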